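**Remark on the chemistry:** the target SMILES has no stereocentre. The two diarylcarbinols formed on the way (11 and 20) are racemic and are oxidised to ketones, so no configuration has to be carried.

## The problem

The target is a diarylmethane in which one CH2 group joins C3 of ring B and C3 of ring C, two 2,6-dihydroxy-4-methoxybenzoyl rings, each time between a hydroxyl and the methoxy group. Ring B is bound through its ketone to ring A (2,4-dihydroxy-6-methylphenyl) and ring C to ring D (4-hydroxy-2-methoxy-6-methylphenyl), so the two benzophenone halves differ by a single O-methyl group. There is no stereocentre and no ring has to be closed; the difficulty lies in crowding and in telling apart sites of almost equal reactivity. Both ketones carry four ortho substituents, so each aryl–carbonyl bond must be made against severe crowding. Mixing the two halves with a one-carbon electrophile would give both homodimers beside the wanted compound, so rings B and C must react in a set order while the equally electron-rich rings A and D stay silent. The end of the synthesis must be neutral and mild: 2,2'-dioxygenated benzophenones close to xanthones under hot base or strong acid, a methylene between two phloroglucinol rings is cleaved or scrambled by acid, and the free heptaphenol is easily oxidised. The ring D methyl ether ortho to the carbonyl would be lost to boron or aluminium halides, which rules out late Lewis-acidic deprotection. The feature that makes the key step possible lies in ring A: C6 (methyl) and C1 (ketone carbon) are neighbours, C2 beside C1 bears oxygen and C4 bears the second oxygen, the pattern left when a 3,5-dioxygenated benzyne takes a carbon nucleophile at the carbon remote from the flanking oxygen and a carbon electrophile at the carbon next to it.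

## Retrosynthesis

**26 from 25.** The last operation only removes three benzyl ethers from rings A and D of 25. No skeletal bond is cut. Keeping these rings as ethers until the end means that only rings B and C are phenolic when the bridge is made. The forward reaction must be a hydrogenolysis that leaves two hindered diaryl ketones and the diarylmethane alone.

**25 from 23 and 22.** The bond between the bridge carbon and ring C is cut. The bridge carbon is first placed on the left half as a (dimethylamino)methyl group in 23. On warming, 23 loses dimethylamine to give the ortho-quinone methide 24, which is captured by ring C of 22. The neighbouring cut, both ring–CH2 bonds at once from 13 and 22 with a one-carbon electrophile, is shorter by one step but statistical. The directed order should give one constitution, because the free positions of rings B and C are pairwise equivalent. The Mannich base 23 goes back to 13 by cutting the ring B–CH2 bond.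

**13 from 12 from 11.** The two MOM ethers of ring B are removed and the ketone is taken back to the carbinol. A tetra-ortho-substituted diaryl ketone is reached more easily by adding an aryl-metal to an aldehyde and oxidising than by acylation, which would also raise a regiochemical question on the phloroglucinol ring. MOM on ring B and benzyl on ring A let acid free ring B alone.

**11 from 6, 7 and 3 (key disconnection).** Two bonds of ring A are cut together: aryl–methyl and aryl–carbinol carbon. The synthon is aryne 9, generated from iodo triflate 6 through the magnesiated triflate 8. It takes the methyl group of 7 and passes on as arylmagnesium 10 to aldehyde 3. The neighbouring cut breaks only the aryl–carbinol bond and starts from a ring that already carries the methyl group; it is used for ring D below. On the left the two-bond cut is preferred because the aryne precursor comes from a symmetrical phenol, so only one kind of ortho-iodination is possible, and because the benzyloxy group beside the triple bond alone decides where methyl and metal go, so the hindered arylmagnesium is formed in place without a separate halogenation of a toluene. The forward reaction must show clean regiochemistry in the aryne addition and must add a di-ortho-substituted arylmagnesium to a 2,6-dialkoxybenzaldehyde.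

**6 from 5 from 4.** The triflate is made from iodophenol 5 by cutting the O–S bond, and 5 by cutting the C–I bond back to commercial 4. The symmetry of 4 makes both positions ortho to the hydroxyl the same.

**3 from 2 from 1.** Only O–C bonds are cut: the two MOM groups of 3 go back to diol 2, and the methyl ether of 2 to commercial 1. The formyl carbon and the 2,4,6-oxygen pattern are bought with the ring, so the left branch needs no metalation of its own and is independent of the right branch. The neighbouring cut, formylation of aryllithium 19, is shorter from 18 but ties both branches to the same metalation; it is kept as the fallback. The forward sequence asks for a selective methylation of the one hydroxyl of 1 that is para to the formyl group.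

**22 from 21 from 20 from 18 and 16.** After the same MOM removal and oxidation-state change as on the left, the right half is cut at the ring C–carbinol bond. Aryllithium 19, formed from 18 by directed metalation between its two MOM ethers, is added to aldehyde 16. Ring D is unsymmetrical, and an aryne route would need an iodo triflate whose iodination could not tell two different ortho positions apart, so the methyl group is bought with the ring.

**18 from 17, and 16 from 15 from 14.** Ether 18 is the double MOM ether of commercial 17. The two hydroxyls of commercial 14 are told apart by the hydrogen bond to the formyl group: benzyl goes on the free 4-hydroxyl to give 15, then methyl on the chelated 2-hydroxyl to give 16.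

## Roads not taken

**Alternative 1: carbonylative Suzuki–Miyaura coupling for the right ketone.**
- Cut: both carbon–carbon bonds at the right-hand carbonyl.
- Forward key step: ring C iodide A2, carbon monoxide and ring D boronic acid A3 are joined by [1,3-bis(2,6-diisopropylphenyl)imidazol-2-ylidene](3-chloropyridine)PdCl2 with Cs2CO3 to give ketone A1.
- Merits: the ketone oxidation state arrives directly, so one oxidation is saved. The step is catalytic and convergent. Bulky carbene ligands of this kind are the ones known to tolerate ortho substituents in carbonylative couplings.
- Weak points: both partners are di-ortho-substituted and electron-rich. After oxidative addition of A2 to zerovalent palladium and CO insertion, transmetalation of A3 onto the acyl complex has to build a tetra-ortho-substituted ketone. Protodeboronation of A3 under carbonate and direct biaryl coupling compete. A3 needs a regio-defined halide of the unsymmetrical ring D, which neither halogenation nor directed lithiation of the parent diether would give cleanly. A1 carries only MOM groups, so its deprotection would free ring D together with ring C and the bridge would have to be made without differentiation.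
- Comparison: this road is better in oxidation-state economy and avoids organolithium reagents. The chosen plan sets against it aryl-metal additions to aldehydes, which are far less sensitive to ortho crowding, and a protecting-group pattern that keeps rings A and D out of the bridge-forming step. The price is two Dess–Martin oxidations.

**Alternative 2: twofold 2-pyranone to acylphloroglucinol recyclisation.**
- Cut: in each of rings B and C, the bond between the acyl-bearing carbon and the hydroxyl-bearing carbon on the bridge side.
- Forward key step: Mg(OMe)2 or NaOMe in methanol opens both lactones of bis-pyranone A5 to methyl esters. In each half the carbanion between the two ketones attacks the ester carbon (Claisen type) and aromatises. The product A4 is the same compound as 25 of the chosen route.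
- Merits: the 2,6-dihydroxy-4-methoxy pattern of rings B and C is fixed by the chain. No protecting groups are needed on these rings. The bridge is present before the rings exist, so no site selectivity on a phloroglucinol is asked for. The road ends one step before the target.
- Weak points: A5 already contains the unsymmetrical bridge, so the problem of joining two near-identical halves is only moved to the pyranone stage, where C3 of a 4-methoxy-2-pyranone is a much poorer nucleophile than a phloroglucinol. Each side chain must be introduced by acylating a pyranone methyl anion with a di-ortho-substituted aroyl unit. Both recyclisations must go in the Claisen mode in one flask, against re-lactonisation and aldol closure onto the aryl ketone.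
- Comparison: in protecting-group economy for rings B and C this road is better. The chosen plan sets against it commercial aromatic rings with the oxygen pattern in place, each carbon–carbon bond formed on a simple monomer, and a bridge-forming step of a known kind on phenols.

**Alternative 3: 4-pyranone-masked tetraketone folded into ring A.**
- Cut: the ring A bond between the acyl-bearing and the methyl-bearing carbon.
- Forward key step: KOH or Ba(OH)2 opens 4-pyranone A7 to tetraketone A8. The methylene between the aryl ketone and the next carbonyl adds to the terminal methyl ketone and dehydrates to benzophenone A6.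
- Merits: the positions of methyl and hydroxyls in ring A are dictated by the chain. No aromatic substitution, iodination selectivity or aryne is involved.
- Weak points: A6 has ring A free and ring B benzylated, the reverse of what the bridge-forming step wants, so protecting groups would have to be exchanged. For ring D the methyl group would have to go on the hydrogen-bonded 2-hydroxyl in the presence of the more reactive 4-hydroxyl. Hot hydroxide on a 2-alkoxy-2'-hydroxybenzophenone invites xanthone closure. A7 itself requires acylation of a pyranone methyl anion with a di-ortho-substituted benzoate.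
- Comparison: in regiochemical certainty for ring A this road is at least as good as the chosen one. The chosen plan sets against it two bonds formed in one operation and a protection pattern that comes out right without exchange.

Key step: step 5

## Route

Step 1
Reactants: 1 2,4,6-trihydroxybenzaldehyde
Product: 2 2,6-dihydroxy-4-methoxybenzaldehyde
Conditions: Me2SO4 (1.0 equiv), K2CO3 (1.0 equiv), acetone, rt to 50 °C
Reagents that add atoms: dimethyl sulfate, COS(=O)(=O)OC
Why: Regioselective Williamson methylation; the 4-hydroxyl, para to the formyl group and outside its hydrogen bond, is the most acidic and is alkylated first, and one equivalent of dimethyl sulfate limits a second methylation at an ortho hydroxyl.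

Step 2
Reactants: 2 2,6-dihydroxy-4-methoxybenzaldehyde
Product: 3 4-methoxy-2,6-bis(methoxymethoxy)benzaldehyde
Conditions: NaH (2.5 equiv), MOMCl (2.5 equiv), THF/DMF, 0 °C to rt
Reagents that add atoms: chloromethyl methyl ether, COCCl
Why: Twofold O-alkylation of the sodium phenoxides with the chloromethyl ether (MOM protection); NaH is used because the second ortho hydroxyl remains hydrogen-bonded to the formyl group and resists amine bases, and the aldehyde has no α-hydrogen.

Step 3
Reactants: 4 3,5-bis(benzyloxy)phenol
Product: 5 3,5-bis(benzyloxy)-2-iodophenol
Conditions: N-iodosuccinimide (1.0 equiv), CH2Cl2, −20 to 0 °C, dark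
Reagents that add atoms: N-iodosuccinimide, O=C1CCC(=O)N1I
Why: Electrophilic aromatic iodination of an electron-rich phenol; the two equivalent positions ortho to the free hydroxyl should be favoured over the para position, which is wedged between two benzyloxy groups, and one equivalent of reagent at low temperature limits twofold iodination.

Step 4
Reactants: 5 3,5-bis(benzyloxy)-2-iodophenol
Product: 6 3,5-bis(benzyloxy)-2-iodophenyl trifluoromethanesulfonate
Conditions: Tf2O, pyridine, CH2Cl2, 0 °C
Reagents that add atoms: trifluoromethanesulfonic anhydride, O=S(=O)(OS(=O)(=O)C(F)(F)F)C(F)(F)F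
Why: O-Sulfonylation of the phenol with triflic anhydride and pyridine; the aryl iodide and the benzyl ethers are inert.

Step 5
Reactants: 6 3,5-bis(benzyloxy)-2-iodophenyl trifluoromethanesulfonate; 7 methylmagnesium bromide; 3 4-methoxy-2,6-bis(methoxymethoxy)benzaldehyde
Product: 11 racemic [2,4-bis(benzyloxy)-6-methylphenyl][4-methoxy-2,6-bis(methoxymethoxy)phenyl]methanol, via 2-magnesiated aryl triflate 8 (not isolated), via 3,5-bis(benzyloxy)benzyne 9 (not isolated), via 2,4-bis(benzyloxy)-6-methylphenylmagnesium bromide 10 (not isolated)
Conditions: 6, MeMgBr (2 equiv), THF, −78 °C; iPrMgCl·LiCl (1.05 equiv) added dropwise, −78 to 0 °C; then 3 (2.5 equiv), 0 °C to rt; aq. NH4Cl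
Reagents that add atoms: none
Why: Iodine–magnesium exchange of 6 with iPrMgCl·LiCl is fast at −78 °C because the C–I carbon lies between a triflyloxy and a benzyloxy group, and the arylmagnesium 8 expels triflate to give aryne 9 while MeMgBr is already present in excess. The methyl group adds to the aryne carbon that carried the triflate, remote from the neighbouring benzyloxy group, because the inductively withdrawing oxygen distorts the triple bond so that this carbon is the more electrophilic one and the negative charge develops on the carbon next to oxygen, where it is stabilised inductively and by oxygen–magnesium coordination; this regiochemistry is the one selectivity the step needs and the 3-benzyloxy group secures it. The arylmagnesium 10 is thus formed exactly at the carbon flanked by methyl and benzyloxy and adds to the carbonyl of aldehyde 3, which has no α-hydrogen and whose MOM oxygens can chelate magnesium. The closest known reaction type is the carbomagnesiation of arynes generated from ortho-iodoaryl sulfonates by halogen–magnesium exchange, with electrophile capture of the new arylmagnesium. No ring is closed. The carbinol carbon is the only new stereocentre; nothing controls it, it forms racemic and is erased by the oxidation of step 6. Aldehyde 3 is charged in excess over total Grignard reagent because surplus MeMgBr also consumes it.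

Step 6
Reactants: 11 racemic [2,4-bis(benzyloxy)-6-methylphenyl][4-methoxy-2,6-bis(methoxymethoxy)phenyl]methanol
Product: 12 [2,4-bis(benzyloxy)-6-methylphenyl][4-methoxy-2,6-bis(methoxymethoxy)phenyl]methanone
Conditions: Dess–Martin periodinane, NaHCO3, CH2Cl2, rt
Reagents that add atoms: none
Why: Dess–Martin oxidation of a secondary diaryl carbinol; the hydrogencarbonate buffer protects the MOM ethers and the easily ionised electron-rich benzhydrol, and the stereocentre disappears.

Step 7
Reactants: 12 [2,4-bis(benzyloxy)-6-methylphenyl][4-methoxy-2,6-bis(methoxymethoxy)phenyl]methanone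
Product: 13 [2,4-bis(benzyloxy)-6-methylphenyl](2,6-dihydroxy-4-methoxyphenyl)methanone
Conditions: HCl (cat.), MeOH/THF, 45 °C
Reagents that add atoms: none
Why: Acid-catalysed acetal exchange (MOM ether cleavage) in methanol, which carries the formaldehyde unit away as dimethoxymethane; benzyl ethers and the aryl methyl ether survive, and the benzoyl group damps the ring enough to keep it from reacting with the liberated acetal.

Step 8
Reactants: 14 2,4-dihydroxy-6-methylbenzaldehyde
Product: 15 4-(benzyloxy)-2-hydroxy-6-methylbenzaldehyde
Conditions: BnBr (1.05 equiv), NaHCO3, MeCN, 80 °C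
Reagents that add atoms: benzyl bromide, BrCc1ccccc1
Why: Regioselective Williamson benzylation; the 4-hydroxyl, para to the formyl group and not hydrogen-bonded, is the more acidic one and is alkylated under hydrogencarbonate while the chelated 2-hydroxyl is left.

Step 9
Reactants: 15 4-(benzyloxy)-2-hydroxy-6-methylbenzaldehyde
Product: 16 4-(benzyloxy)-2-methoxy-6-methylbenzaldehyde
Conditions: MeI, K2CO3, DMF, rt
Reagents that add atoms: iodomethane, CI
Why: Williamson methylation of the remaining hydrogen-bonded phenol with carbonate in DMF; this fixes the ring D methyl ether that distinguishes the right half.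

Step 10
Reactants: 17 5-methoxybenzene-1,3-diol
Product: 18 1-methoxy-3,5-bis(methoxymethoxy)benzene
Conditions: MOMCl, iPr2NEt, CH2Cl2, 0 °C to rt
Reagents that add atoms: chloromethyl methyl ether, COCCl
Why: O-Alkylation of both phenols with the chloromethyl ether under amine base (MOM protection); MOM is chosen because it directs the lithiation of step 11 and is later removed by acid without touching benzyl ethers.

Step 11
Reactants: 18 1-methoxy-3,5-bis(methoxymethoxy)benzene; 16 4-(benzyloxy)-2-methoxy-6-methylbenzaldehyde
Product: 20 racemic [4-(benzyloxy)-2-methoxy-6-methylphenyl][4-methoxy-2,6-bis(methoxymethoxy)phenyl]methanol, via 4-methoxy-2,6-bis(methoxymethoxy)phenyllithium 19 (not isolated)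
Conditions: 18, n-BuLi, TMEDA, THF, 0 °C; then 16, −78 °C to rt; aq. NH4Cl
Reagents that add atoms: none
Why: Directed ortho-metalation at the carbon between the two MOM ethers, which is flanked by two strong coordinating groups and is deprotonated in preference to the carbons next to the weaker methoxy director, followed by 1,2-addition of the aryllithium to a non-enolisable aromatic aldehyde, which is much faster than deprotonation of the ortho methyl group; the carbinol is racemic and is oxidised in step 12.

Step 12
Reactants: 20 racemic [4-(benzyloxy)-2-methoxy-6-methylphenyl][4-methoxy-2,6-bis(methoxymethoxy)phenyl]methanol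
Product: 21 [4-(benzyloxy)-2-methoxy-6-methylphenyl][4-methoxy-2,6-bis(methoxymethoxy)phenyl]methanone
Conditions: Dess–Martin periodinane, NaHCO3, CH2Cl2, rt
Reagents that add atoms: none
Why: Buffered Dess–Martin oxidation of the diaryl carbinol, as in step 6; the stereocentre disappears.

Step 13
Reactants: 21 [4-(benzyloxy)-2-methoxy-6-methylphenyl][4-methoxy-2,6-bis(methoxymethoxy)phenyl]methanone
Product: 22 [4-(benzyloxy)-2-methoxy-6-methylphenyl](2,6-dihydroxy-4-methoxyphenyl)methanone
Conditions: HCl (cat.), MeOH/THF, 45 °C
Reagents that add atoms: none
Why: Acid-catalysed MOM ether cleavage in methanol, as in step 7; the mild acid and moderate temperature are well below what xanthone closure or methyl ether cleavage would need.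

Step 14
Reactants: 13 [2,4-bis(benzyloxy)-6-methylphenyl](2,6-dihydroxy-4-methoxyphenyl)methanone
Product: 23 [2,4-bis(benzyloxy)-6-methylphenyl]{3-[(dimethylamino)methyl]-2,6-dihydroxy-4-methoxyphenyl}methanone
Conditions: Eschenmoser's salt (1.0 equiv), Et3N, CH2Cl2, 0 °C to rt
Reagents that add atoms: N,N-dimethylmethyleneiminium iodide (Eschenmoser's salt), C=[N+](C)C.[I-]
Why: Mannich aminomethylation of a phenol with a preformed iminium salt; only ring B has free phenols, its positions 3 and 5 are equivalent, and one equivalent of the salt acting on the phenoxide should stop at the mono-Mannich base while the bis(benzyl ether) ring A stays unreactive.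

Step 15
Reactants: 23 [2,4-bis(benzyloxy)-6-methylphenyl]{3-[(dimethylamino)methyl]-2,6-dihydroxy-4-methoxyphenyl}methanone; 22 [4-(benzyloxy)-2-methoxy-6-methylphenyl](2,6-dihydroxy-4-methoxyphenyl)methanone
Product: 25 [3-({3-[4-(benzyloxy)-2-methoxy-6-methylbenzoyl]-2,4-dihydroxy-6-methoxyphenyl}methyl)-2,6-dihydroxy-4-methoxyphenyl][2,4-bis(benzyloxy)-6-methylphenyl]methanone, via ortho-quinone methide of ring B 24 (not isolated)
Conditions: 22 (2 equiv), toluene, 90 °C, N2 stream
Reagents that add atoms: none
Why: Thermal loss of dimethylamine from the phenolic Mannich base gives ortho-quinone methide 24, which is captured at carbon by the phloroglucinol ring C of 22 (conjugate addition, then rearomatisation), the established directed way to unsymmetrical methylene-bridged acylphloroglucinols; 22 is in excess so that 24 meets it before a second molecule of 23, its two free positions are equivalent, and rings A and D have no free phenol.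

Step 16
Reactants: 25 [3-({3-[4-(benzyloxy)-2-methoxy-6-methylbenzoyl]-2,4-dihydroxy-6-methoxyphenyl}methyl)-2,6-dihydroxy-4-methoxyphenyl][2,4-bis(benzyloxy)-6-methylphenyl]methanone
Product: 26 [3-({2,4-dihydroxy-3-(4-hydroxy-2-methoxy-6-methylbenzoyl)-6-methoxyphenyl}methyl)-2,6-dihydroxy-4-methoxyphenyl](2,4-dihydroxy-6-methylphenyl)methanone (target, CNP0596095.0)
Conditions: H2 (1 atm), Pd/C (10 wt % Pd), EtOAc/MeOH, rt
Reagents that add atoms: none
Why: Hydrogenolysis of three aryl benzyl ethers over Pd/C under neutral conditions; the diaryl ketones are twisted by four ortho substituents and chelated by ortho hydroxyls, so they should be reduced far more slowly than the O-benzyl bonds are cleaved, and the diarylmethane and the methyl ethers are inert.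

## Compound list

1 | 2,4,6-trihydroxybenzaldehyde | O=Cc1c(O)cc(O)cc1O | starting material
2 | 2,6-dihydroxy-4-methoxybenzaldehyde | COc1cc(O)c(C=O)c(O)c1 | intermediate
3 | 4-methoxy-2,6-bis(methoxymethoxy)benzaldehyde | O=Cc1c(OCOC)cc(OC)cc1OCOC | intermediate
4 | 3,5-bis(benzyloxy)phenol | Oc1cc(OCc2ccccc2)cc(OCc2ccccc2)c1 | starting material
5 | 3,5-bis(benzyloxy)-2-iodophenol | Oc1cc(OCc2ccccc2)cc(OCc2ccccc2)c1I | intermediate
6 | 3,5-bis(benzyloxy)-2-iodophenyl trifluoromethanesulfonate | FC(F)(F)S(=O)(=O)Oc1cc(OCc2ccccc2)cc(OCc2ccccc2)c1I | intermediate
7 | methylmagnesium bromide | C[Mg]Br | starting material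
8 | [2,4-bis(benzyloxy)-6-(trifluoromethanesulfonyloxy)phenyl]magnesium chloride | FC(F)(F)S(=O)(=O)Oc1cc(OCc2ccccc2)cc(OCc2ccccc2)c1[Mg]Cl | intermediate (not isolated)
9 | 3,5-bis(benzyloxy)benzyne (1,2-didehydro-3,5-bis(benzyloxy)benzene) | C1(OCc2ccccc2)=CC(OCc2ccccc2)=CC#C1 | intermediate (not isolated)
10 | [2,4-bis(benzyloxy)-6-methylphenyl]magnesium bromide | Cc1cc(OCc2ccccc2)cc(OCc2ccccc2)c1[Mg]Br | intermediate (not isolated)
11 | racemic [2,4-bis(benzyloxy)-6-methylphenyl][4-methoxy-2,6-bis(methoxymethoxy)phenyl]methanol | Cc1cc(OCc2ccccc2)cc(OCc2ccccc2)c1C(O)c1c(OCOC)cc(OC)cc1OCOC | intermediate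
12 | [2,4-bis(benzyloxy)-6-methylphenyl][4-methoxy-2,6-bis(methoxymethoxy)phenyl]methanone | Cc1cc(OCc2ccccc2)cc(OCc2ccccc2)c1C(=O)c1c(OCOC)cc(OC)cc1OCOC | intermediate
13 | [2,4-bis(benzyloxy)-6-methylphenyl](2,6-dihydroxy-4-methoxyphenyl)methanone | Cc1cc(OCc2ccccc2)cc(OCc2ccccc2)c1C(=O)c1c(O)cc(OC)cc1O | intermediate
14 | 2,4-dihydroxy-6-methylbenzaldehyde | Cc1cc(O)cc(O)c1C=O | starting material
15 | 4-(benzyloxy)-2-hydroxy-6-methylbenzaldehyde | Cc1cc(OCc2ccccc2)cc(O)c1C=O | intermediate
16 | 4-(benzyloxy)-2-methoxy-6-methylbenzaldehyde | Cc1cc(OCc2ccccc2)cc(OC)c1C=O | intermediate
17 | 5-methoxybenzene-1,3-diol | COc1cc(O)cc(O)c1 | starting material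
18 | 1-methoxy-3,5-bis(methoxymethoxy)benzene | COCOc1cc(OC)cc(OCOC)c1 | intermediate
19 | [4-methoxy-2,6-bis(methoxymethoxy)phenyl]lithium | [Li]c1c(OCOC)cc(OC)cc1OCOC | intermediate (not isolated)
20 | racemic [4-(benzyloxy)-2-methoxy-6-methylphenyl][4-methoxy-2,6-bis(methoxymethoxy)phenyl]methanol | Cc1cc(OCc2ccccc2)cc(OC)c1C(O)c1c(OCOC)cc(OC)cc1OCOC | intermediate
21 | [4-(benzyloxy)-2-methoxy-6-methylphenyl][4-methoxy-2,6-bis(methoxymethoxy)phenyl]methanone | Cc1cc(OCc2ccccc2)cc(OC)c1C(=O)c1c(OCOC)cc(OC)cc1OCOC | intermediate
22 | [4-(benzyloxy)-2-methoxy-6-methylphenyl](2,6-dihydroxy-4-methoxyphenyl)methanone | Cc1cc(OCc2ccccc2)cc(OC)c1C(=O)c1c(O)cc(OC)cc1O | intermediate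
23 | [2,4-bis(benzyloxy)-6-methylphenyl]{3-[(dimethylamino)methyl]-2,6-dihydroxy-4-methoxyphenyl}methanone | Cc1cc(OCc2ccccc2)cc(OCc2ccccc2)c1C(=O)c1c(O)cc(OC)c(CN(C)C)c1O | intermediate
24 | 2-[2,4-bis(benzyloxy)-6-methylbenzoyl]-3-hydroxy-5-methoxy-6-methylidenecyclohexa-2,4-dien-1-one | C=C1C(OC)=CC(O)=C(C(=O)c2c(C)cc(OCc3ccccc3)cc2OCc2ccccc2)C1=O | intermediate (not isolated)
25 | [3-({3-[4-(benzyloxy)-2-methoxy-6-methylbenzoyl]-2,4-dihydroxy-6-methoxyphenyl}methyl)-2,6-dihydroxy-4-methoxyphenyl][2,4-bis(benzyloxy)-6-methylphenyl]methanone | COc1cc(O)c(C(=O)c2c(C)cc(OCc3ccccc3)cc2OCc2ccccc2)c(O)c1Cc1c(OC)cc(O)c(C(=O)c2c(C)cc(OCc3ccccc3)cc2OC)c1O | intermediate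
26 | [3-({2,4-dihydroxy-3-(4-hydroxy-2-methoxy-6-methylbenzoyl)-6-methoxyphenyl}methyl)-2,6-dihydroxy-4-methoxyphenyl](2,4-dihydroxy-6-methylphenyl)methanone | COc1cc(O)c(C(=O)c2c(C)cc(O)cc2O)c(O)c1Cc1c(OC)cc(O)c(C(=O)c2c(C)cc(O)cc2OC)c1O | target

## Step count and least certain steps

Total: 16 steps. Longest linear sequence: 8 steps (1, 2, 5, 6, 7, 14, 15, 16 from 1; equally 3, 4, 5, 6, 7, 14, 15, 16 from 4). The right branch from 14 (steps 8, 9, 11, 12, 13, 15, 16) has 7 steps.

**Step 5 (key step).**
- What may go wrong: the aryne may be intercepted by a nucleophile other than methyl (the isopropyl Grignard reagent or one of the arylmagnesium species). The crowded arylmagnesium may also add too slowly to the electron-rich aldehyde and be protonated on work-up.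
- Fallback: the ring A–carbinol bond alone is formed, with the methyl group already on the ring. It sets out from 14 and 18. Twofold benzylation of 14 (BnBr, K2CO3, DMF) should give 2,4-bis(benzyloxy)-6-methylbenzaldehyde F1. Addition of aryllithium 19, made from 18 as in step 11, to F1 comes back to the route at 11.

**Step 1.**
- What may go wrong: methylation of an ortho hydroxyl in place of or in addition to the 4-hydroxyl, because the three phenols of 1 differ only moderately in acidity.
- Fallback: the formyl group is introduced on a ring whose oxygens are already differentiated, instead of differentiating the oxygens of an aldehyde. It sets out from 18. Directed metalation (n-BuLi, TMEDA, THF, 0 °C) as in step 11 gives aryllithium 19, which is formylated with DMF at −78 °C to rt. The fallback replaces steps 1 and 2, comes back to the route at 3 and makes no compound outside the list (F0).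

**Step 3.**
- What may go wrong: iodination at the position para to the hydroxyl, or twofold iodination, in competition with the wanted ortho attack.
- Fallback: the iodine is placed by directed metalation. It sets out from 4. Carbamoylation (ClCONEt2, K2CO3, MeCN) should give 3,5-bis(benzyloxy)phenyl N,N-diethylcarbamate F2. s-BuLi/TMEDA in THF at −78 °C should lithiate between the carbamate and a benzyloxy group to give [2,4-bis(benzyloxy)-6-(diethylcarbamoyloxy)phenyl]lithium F3. Quenching with iodine gives 3,5-bis(benzyloxy)-2-iodophenyl N,N-diethylcarbamate F4. Hydrolysis (KOH, EtOH, reflux) comes back to the route at 5.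

**Step 15.**
- What may go wrong: the quinone methide may form slowly, or it may react with a second molecule of the Mannich base, so that oligomers grow at the expense of the cross-coupled product.
- Fallback: the directed order is given up. It sets out from 13 and 22. The two are condensed together with aqueous formaldehyde and a little KOH in ethanol at 0 °C to rt, with 22 in threefold excess so that most of 13 ends in the mixed dimer. The three dimers carry four, three and two benzyl groups and should separate by chromatography. The fallback comes back at 25 and makes no compound outside the list (F0).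

**Step 16.**
- What may go wrong: partial reduction of a diaryl ketone, or sluggish cleavage on the large and poorly soluble tribenzyl ether.
- Fallback: the benzyl groups are removed at the monomer stage, where a reduced by-product is easier to detect and remove, and the bridge is then made on free phenols. It sets out from 13 and 22. Hydrogenolysis (H2, Pd/C) should give (2,4-dihydroxy-6-methylphenyl)(2,6-dihydroxy-4-methoxyphenyl)methanone F5 from 13 and (2,6-dihydroxy-4-methoxyphenyl)(4-hydroxy-2-methoxy-6-methylphenyl)methanone F6 from 22. Aminomethylation of F5 with Eschenmoser's salt should give {3-[(dimethylamino)methyl]-2,6-dihydroxy-4-methoxyphenyl}(2,4-dihydroxy-6-methylphenyl)methanone F7. Warming F7 with an excess of F6 should pass through 2-(2,4-dihydroxy-6-methylbenzoyl)-3-hydroxy-5-methoxy-6-methylidenecyclohexa-2,4-dien-1-one F8 and come back at 26.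
- Cost of the fallback: site selectivity then rests only on the higher nucleophilicity of the phloroglucinol rings B and C over the resorcinol-type rings A and D.

## Further compounds

F1 | step 5 | 2,4-bis(benzyloxy)-6-methylbenzaldehyde | Cc1cc(OCc2ccccc2)cc(OCc2ccccc2)c1C=O
F0 | step 1 | none | none
F2 | step 3 | 3,5-bis(benzyloxy)phenyl N,N-diethylcarbamate | CCN(CC)C(=O)Oc1cc(OCc2ccccc2)cc(OCc2ccccc2)c1
F3 | step 3 | [2,4-bis(benzyloxy)-6-(diethylcarbamoyloxy)phenyl]lithium | CCN(CC)C(=O)Oc1cc(OCc2ccccc2)cc(OCc2ccccc2)c1[Li]
F4 | step 3 | 3,5-bis(benzyloxy)-2-iodophenyl N,N-diethylcarbamate | CCN(CC)C(=O)Oc1cc(OCc2ccccc2)cc(OCc2ccccc2)c1I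
F0 | step 15 | none | none
F5 | step 16 | (2,4-dihydroxy-6-methylphenyl)(2,6-dihydroxy-4-methoxyphenyl)methanone | Cc1cc(O)cc(O)c1C(=O)c1c(O)cc(OC)cc1O
F6 | step 16 | (2,6-dihydroxy-4-methoxyphenyl)(4-hydroxy-2-methoxy-6-methylphenyl)methanone | Cc1cc(O)cc(OC)c1C(=O)c1c(O)cc(OC)cc1O
F7 | step 16 | {3-[(dimethylamino)methyl]-2,6-dihydroxy-4-methoxyphenyl}(2,4-dihydroxy-6-methylphenyl)methanone | Cc1cc(O)cc(O)c1C(=O)c1c(O)cc(OC)c(CN(C)C)c1O
F8 | step 16 | 2-(2,4-dihydroxy-6-methylbenzoyl)-3-hydroxy-5-methoxy-6-methylidenecyclohexa-2,4-dien-1-one | C=C1C(OC)=CC(O)=C(C(=O)c2c(C)cc(O)cc2O)C1=O
A1 | alternative 1 | [4-methoxy-2,6-bis(methoxymethoxy)phenyl][2-methoxy-4-(methoxymethoxy)-6-methylphenyl]methanone | COc1cc(OCOC)c(C(=O)c2c(C)cc(OCOC)cc2OC)c(OCOC)c1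
A2 | alternative 1 | 2-iodo-5-methoxy-1,3-bis(methoxymethoxy)benzene | COCOc1cc(OC)cc(OCOC)c1I
A3 | alternative 1 | [2-methoxy-4-(methoxymethoxy)-6-methylphenyl]boronic acid | COCOc1cc(C)c(B(O)O)c(OC)c1
A4 | alternative 2 | tri-O-benzyl ether of the target, identical with 25 | COc1cc(O)c(C(=O)c2c(C)cc(OCc3ccccc3)cc2OCc2ccccc2)c(O)c1Cc1c(OC)cc(O)c(C(=O)c2c(C)cc(OCc3ccccc3)cc2OC)c1O
A5 | alternative 2 | 3-({6-[2-(2,4-bis(benzyloxy)-6-methylphenyl)-2-oxoethyl]-4-methoxy-2-oxo-2H-pyran-3-yl}methyl)-6-{2-[4-(benzyloxy)-2-methoxy-6-methylphenyl]-2-oxoethyl}-4-methoxy-2H-pyran-2-one | O=c1oc(CC(=O)c2c(C)cc(OCc3ccccc3)cc2OCc2ccccc2)cc(OC)c1Cc1c(OC)cc(CC(=O)c2c(C)cc(OCc3ccccc3)cc2OC)oc1=O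
A6 | alternative 3 | [2,6-bis(benzyloxy)-4-methoxyphenyl](2,4-dihydroxy-6-methylphenyl)methanone | Cc1cc(O)cc(O)c1C(=O)c1c(OCc2ccccc2)cc(OC)cc1OCc1ccccc1
A7 | alternative 3 | 2-{2-[2,6-bis(benzyloxy)-4-methoxyphenyl]-2-oxoethyl}-6-methyl-4H-pyran-4-one | Cc1cc(=O)cc(CC(=O)c2c(OCc3ccccc3)cc(OC)cc2OCc2ccccc2)o1
A8 | alternative 3 | 1-[2,6-bis(benzyloxy)-4-methoxyphenyl]octane-1,3,5,7-tetraone | CC(=O)CC(=O)CC(=O)CC(=O)c1c(OCc2ccccc2)cc(OC)cc1OCc1ccccc1
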